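In a one-step world, first and second end groups simply join to links at a rate k[first][second], and whichever end group is scarcer sets the end point.

| flask | first end groups | second end groups | third end groups | remark | time |
|---|---|---|---|---|---|
| winter | 0.10 M | 0.023 M | 0.010 M | run made earlier |  |
| spring | 0.10 M | 0.062 M | 0.010 M | run made earlier |  |
| autumn | 0.12 M | 0.10 M | 0.010 M | run made earlier |  |
| west | 0.030 M | 0.100 M | 0.0400 M |  | 15 h |
| east | 0.10 M | 0.0600 M | 0.0100 M |  | 15 h |
| south-west | 0.10 M | 0.0300 M | 0.0100 M |  | 15 h |
| north-east | 0.30 M | 0.0600 M | 0.00250 M |  | 15 h |
| north-west | 0.10 M | 0.100 M | 0.0100 M |  | 15 h |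

| run | time / h | links / % |
|---|---|---|
| winter | 0.500 | 3.8 |
| winter | 1.33 | 7.6 |
| winter | 2.50 | 7.7 |
| winter | 4.00 | 10.1 |
| winter | 6.00 | 11.1 |
| winter | 8.00 | 12.5 |
| spring | 0.667 | 11.5 |
| spring | 1.00 | 15.2 |
| spring | 1.50 | 18.1 |
| spring | 2.50 | 22.5 |
| spring | 5.00 | 27.2 |
| spring | 8.00 | 31.2 |
| autumn | 0.667 | 17.1 |
| autumn | 1.00 | 21.2 |
| autumn | 2.00 | 28.8 |
| autumn | 4.00 | 33.4 |
| autumn | 8.00 | 39.7 |

(scatter of a reading: 0.5 percentage points)

- the flasks by amount of links, in percent of the first end groups charged, highest first, at 15 h (west / east / south-west / north-east / north-west)
- the same order at 1.5 h (west / east / south-west / north-east / north-west)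
- the amount of links, in percent of the first end groups charged of the flask you put first, at 15 h
- the amount of links, in percent of the first end groups charged of the flask you put last, at 15 h



I start by replacing the early curve by its mean. The first spring reading, 0.0115 M of links at 0.667 h, taken over the mean concentrations of that interval, gives k ≈ 3.25 M⁻¹ h⁻¹. In this world the limiting reagent of west, its first end groups, is nearly all turned into links by 15 h, and north-east, where second end groups are scarcer, ends at 20.0% of its first end groups.

The autumn run refutes this world. With the end groups left by subtraction, one step predicts 0.0123 M h⁻¹ at 8.00 h, but the last interval shows 0.00189 M h⁻¹, which is less. So either the end groups are not free as counted, or links go elsewhere.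

I therefore add one number for that loss: Y, the links formed per unit charge of the scarcer end group. At the last readings, Y is 54.3% in winter, 50.3% in spring and 47.6% in autumn. Their mean, the carried yield on the scarcer charge, is 50.8%, about half. This addition takes west to 50.8% and north-east to 10.2%.

The rest stays open. Over the spread of Y, north-east reads 9.53% to 10.9%, an estimate and not a limit. Y reads higher in winter than in spring and higher in spring than in autumn, and the winter readings still rose by 1.4 percentage points over the last interval, so I lean upward. Third end groups stand at 0.010 M in winter, spring and autumn alike, so Y carries no test of them. Y ties west with north-west and says nothing about 1.5 h.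

The forecast, holding that “the rate constant falls with time”, gives west > north-west > east > south-west > north-east at 15 h and west > north-west > east > south-west > north-east at 1.5 h, with 74% first and 16% last, so its top stands above my 50.8%.

The flasks give west > north-west > east > south-west > north-east at 15 h and west > north-west > east > north-east > south-west at 1.5 h, with 59.9% first and 13.2% last.

    second end groups + third end groups → links of the second sort (k = 0.0750 M⁻¹ min⁻¹)
    first end groups + second end groups → links (k = 0.0740 M⁻¹ min⁻¹)
    links ⇌ isomer of the product (K = 0.470, k = 0.0110 min⁻¹)
    2 first end groups → self-condensation product (k = 0.0180 M⁻¹ min⁻¹)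

At 15.0 h Y in north-east is 66.2%, above the 54.3% read in winter at 8.00 h, and 50.8% gave 10.2% where north-east holds 13.2%. The neighbouring flask is north-east with 0.51 M of first end groups, and there the north-east Y gives 7.79%. That flask holds 7.90% of links at 15.0 h, with 0.36% of its second end groups still unbound.

All runs stem from a simulated flask from invented constants; noise was put on by code.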